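The carbocycle of the target (C4a, C5, C6, C7, C8, C8a of the chromenedione) contains the array C5(=O)–C6Me2–C7(=O)–C8Me2. This array is exactly the four-membered ring of the dimethylketene dimer. Everything rests on inserting the two missing carbons, C4a and C8a, into one C(O)–CMe2 bond of achiral, symmetric 2,2,4,4-tetramethylcyclobutane-1,3-dione. In one operation lithium ethoxyacetylide adds, the strained cyclobutanolate opens by retro-aldol cleavage, and the enolate recloses 6-endo-dig on the ynone. The ring thus grows from four to six atoms. Hydrolysis gives syncarpic acid. A domino Knoevenagel/hetero-Diels–Alder reaction with isobutyraldehyde and (+)-β-pinene then builds the pyran ring, spiro centre C2 and C4.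

Key step: step 1

Assumption: (1R,5R)-(+)-β-pinene of high enantiomeric purity is taken to be purchasable; it matches the pinane part of the target (1'S,5'R), because the CIP ranking at C-1' changes when the C2–O bond is formed.

Locants: chromene numbering for the target (O1, spiro C2, C3, C4, C4a, C5 to C8, C8a), primed locants for the pinane part.

Step 1
Reactants: 1 2,2,4,4-tetramethylcyclobutane-1,3-dione; 2 ethoxyacetylene
Product: 7 5-ethoxy-2,2,6,6-tetramethylcyclohex-4-ene-1,3-dione, via lithium ethoxyacetylide 3 (not isolated), via lithium cyclobutanolate adduct 4 (not isolated), via ring-opened ynone enolate 5 (not isolated), via ring-expanded vinyllithium 6 (not isolated)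
Conditions: 2 (1.05 equiv), n-BuLi (1.0 equiv), THF, −78 °C; 1 (1.0 equiv), −78 °C; DMPU, −78 to 23 °C; AcOH quench
Reagents that add atoms: none
Why: Proposed new method: acetylide 3 adds 1,2 to one of the two equivalent carbonyl groups of 1 (alkoxyacetylide carbonyl addition), and on warming the strained β-keto cyclobutanolate 4 cleaves a ring C(O)–CMe2 bond in a retro-aldol step to ynone enolate 5, which holds no acidic C–H that could quench it. The fully substituted enolate carbon of 5 then attacks the ethoxy-bearing alkyne carbon in an intramolecular Michael addition, a 6-endo-dig closure of the carbocycle, and vinyllithium 6 is protonated on quench to 7, so all four ring atoms of 1 are kept, the two alkyne carbons are inserted and the ring grows from four to six atoms. The closest known reaction types are the base-induced retro-aldol opening of 3-hydroxy-2,2,4,4-tetramethylcyclobutanone, the alkoxide-catalysed ester-anion enlargement of 1 to hexamethylcyclohexane-1,3,5-trione and endo-dig Michael carbocyclisations of enolates onto ynones. No stereocentre is formed. The step needs mono-addition, secured by consuming 1 with one equivalent of 3 at −78 °C before cleavage starts, the right insertion regiochemistry, secured by the symmetry of 1 and by the polarity of the acyl ynol ether whose only Michael terminus is the carbon bearing OEt, and C- over O-closure, favoured by the soft ynone acceptor. Release of cyclobutane strain should make the sequence irreversible.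

Step 2
Reactants: 7 5-ethoxy-2,2,6,6-tetramethylcyclohex-4-ene-1,3-dione
Product: 8 syncarpic acid (5-hydroxy-2,2,6,6-tetramethylcyclohex-4-ene-1,3-dione)
Conditions: 2 M aq HCl, THF, 60 °C; isolation by NaHCO3 extraction and re-acidification
Reagents that add atoms: water, O
Why: Acid-catalysed hydrolysis of a vinylogous ester by addition–elimination of water at C-5 of the O-protonated enone should release ethanol and the strongly acidic enol 8, since the gem-dimethyl-blocked β-diketone cannot enolise and tolerates acid, whereas basic hydrolysis would invite retro-Claisen cleavage; no stereocentre is involved.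

Step 3
Reactants: 8 syncarpic acid; 9 isobutyraldehyde; 10 (1R,5R)-(+)-β-pinene
Product: 12 (1'S,2S,4R,5'R)-4-isopropyl-6,6,6',6',8,8-hexamethyl-3,4-dihydrospiro[chromene-2,2'-bicyclo[3.1.1]heptane]-5,7(6H,8H)-dione (target), via isobutylidene trione 11 (not isolated)
Conditions: 9 (1.5 equiv), 10 (3 equiv), ethylenediammonium diacetate (cat.), 4 Å molecular sieves, toluene, 60 °C; chromatography
Reagents that add atoms: none
Why: In this domino Knoevenagel condensation/inverse-electron-demand hetero-Diels–Alder reaction 8 and 9 condense to the symmetric oxadiene 11 (no E/Z issue), whose alkylidene carbon bonds to the CH2 terminus and whose carbonyl oxygen bonds to the disubstituted carbon of 10 on the alkene face anti to the gem-dimethyl bridge, which sets C2 as S, while C4 (R) follows from the orientation that puts the isopropyl group on the side of bridgehead C-1', a choice that the pinane biases only weakly, so that any C4 epimer formed beside 12 is removed by chromatography.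

Compound list
1 | 2,2,4,4-tetramethylcyclobutane-1,3-dione (dimethylketene dimer, dione form) | CC1(C)C(=O)C(C)(C)C1=O | starting material
2 | ethoxyacetylene (ethoxyethyne, hexane solution) | C#COCC | starting material
3 | lithium ethoxyacetylide | [Li]C#COCC | intermediate
4 | lithium 1-(ethoxyethynyl)-2,2,4,4-tetramethyl-3-oxocyclobutan-1-olate | [Li+].[O-]C1(C#COCC)C(C)(C)C(=O)C1(C)C | intermediate
5 | lithium C5,C6-enolate of 1-ethoxy-4,4,6-trimethylhept-1-yne-3,5-dione | [Li+].CCOC#CC(=O)C(C)(C)C([O-])=C(C)C | intermediate
6 | 5-ethoxy-4-lithio-2,2,6,6-tetramethylcyclohex-4-ene-1,3-dione | CCOC1=C([Li])C(=O)C(C)(C)C(=O)C1(C)C | intermediate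
7 | 5-ethoxy-2,2,6,6-tetramethylcyclohex-4-ene-1,3-dione (syncarpic acid ethyl enol ether) | CCOC1=CC(=O)C(C)(C)C(=O)C1(C)C | intermediate
8 | syncarpic acid, enol form (5-hydroxy-2,2,6,6-tetramethylcyclohex-4-ene-1,3-dione) | OC1=CC(=O)C(C)(C)C(=O)C1(C)C | intermediate
9 | isobutyraldehyde (2-methylpropanal) | CC(C)C=O | starting material
10 | (1R,5R)-(+)-β-pinene (6,6-dimethyl-2-methylidenebicyclo[3.1.1]heptane) | C=C1CC[C@@H]2C[C@H]1C2(C)C | starting material
11 | 2,2,4,4-tetramethyl-6-(2-methylpropylidene)cyclohexane-1,3,5-trione | CC(C)C=C1C(=O)C(C)(C)C(=O)C(C)(C)C1=O | intermediate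
12 | (1'S,2S,4R,5'R)-spiro[chromene-2,2'-pinane]dione; O1 anti to the gem-dimethyl bridge, isopropyl at C4 cis to bridgehead C-1' | CC(C)[C@H]1C[C@]2(CC[C@@H]3C[C@H]2C3(C)C)OC2=C1C(=O)C(C)(C)C(=O)C2(C)C | target

Total step count: 3
Longest linear sequence: 3 steps (1 to 7 to 8 to 12)

Steps most likely to fail

**Step 1 (Proposed new method).**
- What may go wrong: the tightly ion-paired lithium alkoxide may not fragment. The ring-opened enolate may close through oxygen instead of carbon. The vinyllithium may add to a second molecule.
- Fallback with known chemistry, setting out from 1 and coming back at 8: the ester-anion ring enlargement known for this very dione is run with a fully substituted, later removable ester anion.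
- The lithium enolate of commercial ethyl 1,3-dithiane-2-carboxylate (LDA, THF, −78 to 23 °C) adds to 1. The cyclobutanolate cleaves, and the liberated enolate closes on the ester in a Dieckmann step. This is again a growth from four to six ring atoms in one operation.
- It should give 8,8,10,10-tetramethyl-1,5-dithiaspiro[5.5]undecane-7,9,11-trione F1.
- Reductive cleavage of both activated C–S bonds (Zn, AcOH, 40 °C) should then give 8, so step 2 is not needed.

**Step 3.**
- What may go wrong: weak control over the mutual orientation of oxadiene and alkene, hence erosion of the configuration at C4. An ene reaction of 10 and Michael addition of a second molecule of 8 to 11 also compete.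
- Fallback, setting out from the crude cycloadduct obtained from 11 and 10 and coming back at 12: C4 is erased and reset under catalyst control, so both epimers converge.
- The mixture of 12 and the (2S,4S)-epimer of 12 F2 is brominated at the tertiary allylic C4–H (Wohl–Ziegler reaction: NBS, AIBN, PhCF3, 80 °C). This gives the 4-bromo-4-isopropyl spirochromenedione F3.
- F3 loses hydrogen bromide (2,6-lutidine, 23 °C) to give the 4-isopropyl-2H-pyran with a C3=C4 double bond F4.
- Asymmetric hydrogenation of this trisubstituted alkene follows (H2, 50 bar, [Ir(cod)((S)-t-Bu-PHOX)]BArF or its ligand antipode, CH2Cl2). The antipode is chosen that delivers hydrogen to the face of C4 turned toward C-3', which should give 12.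

**Step 2.**
- What may go wrong: slow attack of water at C-5, which is shielded by the neighbouring CMe2 group, followed by ring cleavage on prolonged heating.
- Fallback, setting out from 7 and coming back at 8: the O–CH2 bond is broken instead of the C-5–O bond. This is SN2 dealkylation of the vinylogous ester with LiI in DMF at 120 °C, followed by acidification with dilute HCl. No new compound is passed.

Further compounds
F1 | step 1 | 8,8,10,10-tetramethyl-1,5-dithiaspiro[5.5]undecane-7,9,11-trione | CC1(C)C(=O)C(C)(C)C(=O)C2(SCCCS2)C1=O
F2 | step 3 | (1'S,2S,4S,5'R)-epimer of 12 (isopropyl cis to C-3') | CC(C)[C@@H]1C[C@]2(CC[C@@H]3C[C@H]2C3(C)C)OC2=C1C(=O)C(C)(C)C(=O)C2(C)C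
F3 | step 3 | 4-bromo-4-isopropyl spirochromenedione (C4 epimers) | CC(C)C1(Br)C[C@]2(CC[C@@H]3C[C@H]2C3(C)C)OC2=C1C(=O)C(C)(C)C(=O)C2(C)C
F4 | step 3 | 4-isopropyl-2H-pyran (C3=C4) spirochromenedione | CC(C)C1=C[C@]2(CC[C@@H]3C[C@H]2C3(C)C)OC2=C1C(=O)C(C)(C)C(=O)C2(C)C
F0 | step 2 | none | none
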